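**Retrosynthetic overview**

1. Feature: both halves are the same trans-fused 2,2-dimethyloxepane/cyclohexane unit with the same absolute configuration (left: oxepane O6–C7–C10–C12–C13–C14–C5 on cyclohexane C2–C3–C4–C5–C14–C16; right: O29–C26–C24–C23–C22–C20–C30 on C30–C31–C32–C33–C19–C20). In each, O–CMe2–C(O)–C is a 2,2-dimethylfuran-3(2H)-one with two carbons (C13–C14, or C22–C20) inserted, and the inserted quaternary carbon also belongs to the cyclohexane.
2. Last skeletal bond C17–C18: sp3–sp3 Negishi coupling of the left C17 iodide with the right C18 alkylzinc. Both halves come from one ketone 21 (C2=O → C2=C1H2 on the left; → C33(CH3)OAc on the right).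
3. Oxepanone: Lewis acid/silane cleavage of the C5–C12 bond of a furanone–alkene photoadduct (two-carbon ring expansion of the furanone).
4. Cyclohexane and cyclobutane: intramolecular [2+2] photocycloaddition of the furanone C12=C5 bond with a tethered isopropenyl group (C5–C14 and C12–C13).
5. Precursor: Sharpless epoxidation and invertive isopropenyl-copper opening set C2 and C16; the furanone is built from the terminal alkyne. Ring order: furanone → cyclohexane + cyclobutane (step 9) → oxepane (step 10).

Key step: step 9

Remarks on the chemistry: atom labels C1–O38 follow the atom order of the target SMILES, and right-half intermediates carry the right-half labels (C18–C33) from step 18 on. C2 is carried as an (S)-configured, equatorial pivalate through the key step, because a ketal at C2 would be reduced by the silane in step 10 and an enolisable β,γ-unsaturated C2 ketone would endanger C16. Compounds 1, 2, 7 and 11 are assumed to be commercial.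

**Route**

Step 1
Reactants: 1 pent-4-yn-1-ol; 2 ethyl (triphenylphosphoranylidene)acetate
Product: 4 ethyl (2E)-hept-2-en-6-ynoate, via pent-4-ynal 3 (not isolated)
Conditions: IBX, DMSO, rt
Reagents that add atoms: none
Why: One-pot IBX oxidation/Wittig olefination avoids isolating the volatile aldehyde, and the stabilised ylide should give the (E)-enoate.

Step 2
Reactants: 4 ethyl (2E)-hept-2-en-6-ynoate
Product: 5 (2E)-hept-2-en-6-yn-1-ol
Conditions: DIBAL-H (2.2 equiv), CH2Cl2, –78 °C; Rochelle salt
Reagents that add atoms: none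
Why: DIBAL-H 1,2-reduction of the enoate should give the (E)-allylic alcohol and leave the alkyne untouched.

Step 3
Reactants: 5 (2E)-hept-2-en-6-yn-1-ol
Product: 6 [(2S,3S)-3-(but-3-yn-1-yl)oxiran-2-yl]methanol
Conditions: Ti(OiPr)4 (cat.), L-(+)-diethyl tartrate (cat.), t-BuOOH, 4 Å MS, CH2Cl2, –20 °C
Reagents that add atoms: tert-butyl hydroperoxide, CC(C)(C)OO
Why: Sharpless asymmetric epoxidation; with L-(+)-tartrate the (E)-allylic alcohol should give the (2S,3S)-epoxide, which fixes C2 and, after inversion, C16.

Step 4
Reactants: 6 [(2S,3S)-3-(but-3-yn-1-yl)oxiran-2-yl]methanol; 7 isopropenylmagnesium bromide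
Product: 8 (2R,3S)-2-(prop-1-en-2-yl)hept-6-yne-1,3-diol
Conditions: 7 (3.5 equiv), CuI (15 mol%), THF, –30 → –10 °C; aq. NH4Cl
Reagents that add atoms: none
Why: Copper-catalysed Grignard opening of a 2,3-epoxy alcohol should occur at the carbon next to the carbinol with SN2 inversion, giving the 1,3-diol with C16 (R) and the C2–O/C16–isopropenyl pair anti; the excess reagent covers deprotonation of O–H and C≡C–H, and any 1,2-diol regioisomer is separable.

Step 5
Reactants: 8 (2R,3S)-2-(prop-1-en-2-yl)hept-6-yne-1,3-diol
Product: 9 (3R,4S)-3-{[tert-butyl(dimethyl)silyl]oxymethyl}-2-methyloct-1-en-7-yn-4-ol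
Conditions: TBSCl (1.05 equiv), imidazole, CH2Cl2, –10 → 0 °C
Reagents that add atoms: tert-butyldimethylsilyl chloride, CC(C)(C)[Si](C)(C)Cl
Why: Silylation at low temperature should discriminate the primary hydroxyl from the hindered secondary one.

Step 6
Reactants: 9 (3R,4S)-3-{[tert-butyl(dimethyl)silyl]oxymethyl}-2-methyloct-1-en-7-yn-4-ol
Product: 10 (3R,4S)-3-{[tert-butyl(dimethyl)silyl]oxymethyl}-2-methyloct-1-en-7-yn-4-yl pivalate
Conditions: PivCl, pyridine, DMAP (cat.), CH2Cl2, rt
Reagents that add atoms: pivaloyl chloride, CC(C)(C)C(Cl)=O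
Why: DMAP-catalysed acylation masks the C2 hydroxyl as an ester that is inert to light, to Lewis acid/silane and to borane, and has no easily abstracted hydrogen.

Step 7
Reactants: 10 (3R,4S)-3-{[tert-butyl(dimethyl)silyl]oxymethyl}-2-methyloct-1-en-7-yn-4-yl pivalate; 11 2-acetoxy-2-methylpropanoyl chloride
Product: 12 (8S,9R)-2-acetoxy-9-{[tert-butyl(dimethyl)silyl]oxymethyl}-2,10-dimethyl-3-oxoundec-10-en-4-yn-8-yl pivalate
Conditions: PdCl2(PPh3)2 (2 mol%), CuI (4 mol%), Et3N, THF, rt
Reagents that add atoms: none
Why: Acyl Sonogashira coupling of a terminal alkyne with an acid chloride that has no α-hydrogen should give the ynone while tolerating silyl ether, ester and alkene.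

Step 8
Reactants: 12 ynone acetate
Product: 14 5-[(3S,4R)-4-{[tert-butyl(dimethyl)silyl]oxymethyl}-5-methyl-3-(pivaloyloxy)hex-5-en-1-yl]-2,2-dimethylfuran-3(2H)-one, via hydroxy ynone 13 (not isolated)
Conditions: K2CO3, MeOH, 0 °C → rt
Reagents that add atoms: none
Why: Methanolysis of the activated α-keto tertiary acetate frees the alkoxide, which should close by 5-endo-dig oxa-Michael addition to the ynone (a methanol adduct of the ynone converges on the same furanone by addition–elimination), the hindered pivalate surviving.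

Step 9
Reactants: 14 furanone with the C4–C3–C2(OPiv)–C16(CH2OTBS)–C14(CH3)=C13H2 tether on C5
Product: 15 tricyclic photoadduct (2,2-dimethyltetrahydrofuran-3-one O6/C7/C10/C12/C5 cis-fused at C5–C12 to cyclobutane C5/C12/C13/C14, which is cis-fused at C5–C14 to cyclohexane C5/C4/C3/C2/C16/C14)
Conditions: hν (λ = 300–350 nm, Pyrex), degassed MeCN, 0.01 M, 0 °C
Reagents that add atoms: none
Why: Excitation (n→π*) and intersystem crossing give the triplet furanone, whose β-carbon C5 bonds to C14 of the isopropenyl group to give a C12/C13 1,4-biradical that closes after spin inversion; the closest known reaction type is the intramolecular enone–alkene [2+2] photocycloaddition of 3(2H)-furanones and other cyclic enones that carry the alkene on a four-atom tether (straight adducts). The cyclohexane closes by 6-exo attack of C5 on C14 through a chair-like transition state and the cyclobutane by 1,4-biradical recombination (C12–C13). C5 and C12 should be cis because a cyclobutane can only be cis-fused to the five-membered ring, and C5/C14 cis because the two-atom C12–C13 link spans one face of the new six-membered ring. C14 is controlled by C16 and C2: in the reacting chair the C17 arm and the C2 pivalate are both equatorial, C16–H eclipses the C14=C13 bond (allylic strain, methylene terminus pseudo-equatorial) and the C15 methyl ends axial, cis to C17. The step needs regioselectivity (C5–C14/C12–C13, not the crossed mode), secured by the tether length, which offers no five-membered alternative, and facial selectivity, secured by the anti C2/C16 pattern, since addition to the other alkene face would require either an axial C17 arm and pivalate or a C16–H/C15 eclipsed rotamer.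

Step 10
Reactants: 15 tricyclic photoadduct
Product: 17 trans-fused 2,2-dimethyloxepan-3-one (C10 ketone; C5–H anti to C14–CH3; C2–OPiv; C17–OTBS), via trimethylsilyl enol ether 16 (not isolated)
Conditions: TMSOTf (1.2 equiv), Et3SiH (5 equiv), 2,6-di-tert-butyl-4-methylpyridine (cat.), CH2Cl2, –78 → –30 °C; then K2CO3, MeOH, 0 °C
Reagents that add atoms: none
Why: Proposed new method: silylation of the C10 carbonyl oxygen turns C5–C12 into a push–pull bond (O6 lone pair as donor, silyloxycarbenium as acceptor) whose heterolysis, driven by cyclobutane strain, should give a seven-membered oxocarbenium ion (C5=O6+) and the C10=C12 silyl enol ether; triethylsilane should then deliver hydride to C5 axially, on the face away from the axial C14 methyl, which gives the trans ring fusion, and methanolysis of the enol ether frees the ketone; the closest known reactions are the retro-aldol step of the de Mayo sequence, Lewis acid ring opening of donor–acceptor cyclobutanes and the TMSOTf/Et3SiH reduction of cyclic oxocarbenium ions.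

Step 11
Reactants: 17 trans-fused oxepan-3-one
Product: 18 (10S)-alcohol (C10–OH cis to C5–H)
Conditions: (R)-Me-CBS (20 mol%), BH3·SMe2, THF, –20 °C; MeOH
Reagents that add atoms: none
Why: Corey–Bakshi–Shibata reduction under reagent control: the oxazaborolidine differentiates the quaternary C7 from the C12 methylene, and the (R)-catalyst should deliver hydride to the face that gives the (S)-carbinol at C10.

Step 12
Reactants: 18 (10S)-alcohol
Product: 19 C10 tert-butyldimethylsilyl ether
Conditions: TBSOTf, 2,6-lutidine, CH2Cl2, 0 °C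
Reagents that add atoms: tert-butyldimethylsilyl trifluoromethanesulfonate, CC(C)(C)[Si](C)(C)OS(=O)(=O)C(F)(F)F
Why: Silyl triflate/lutidine silylation should protect the hindered neopentyl-type secondary alcohol.

Step 13
Reactants: 19 C10 silyl ether with C2 pivalate
Product: 20 C2 alcohol (equatorial OH; C10–OTBS; C17–OTBS)
Conditions: DIBAL-H (3 equiv), CH2Cl2, –78 °C; Rochelle salt
Reagents that add atoms: none
Why: Reductive cleavage of the pivalate by DIBAL-H should leave both silyl ethers intact.

Step 14
Reactants: 20 C2 alcohol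
Product: 21 C2 ketone (common to both halves)
Conditions: Dess–Martin periodinane, NaHCO3, CH2Cl2, rt
Reagents that add atoms: none
Why: Dess–Martin oxidation under buffered conditions should give the β-silyloxy ketone without β-elimination; the equatorial C16 arm is the thermodynamic epimer.

Step 15
Reactants: 21 C2 ketone
Product: 22 left-half exocyclic alkene (C2=C1H2; C10–OTBS; C17–OTBS)
Conditions: Ph3PCH3Br, KOtBu, toluene, 0 °C → rt
Reagents that add atoms: methyltriphenylphosphonium bromide, C[P+](c1ccccc1)(c1ccccc1)c1ccccc1.[Br-]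
Why: Wittig methylenation of the cyclohexanone installs C1.

Step 16
Reactants: 22 left-half exocyclic alkene
Product: 23 left-half primary alcohol (C17–OH; C10–OTBS)
Conditions: HF·pyridine, pyridine, THF, 0 °C
Reagents that add atoms: none
Why: Buffered HF·pyridine should cleave the primary silyl ether much faster than the hindered secondary one at C10.

Step 17
Reactants: 23 left-half primary alcohol
Product: 24 left-half C17 iodide
Conditions: I2, PPh3, imidazole, CH2Cl2, 0 °C → rt
Reagents that add atoms: iodine, II
Why: Appel-type iodination converts the primary alcohol to the iodide with neutral reagents.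

Step 18
Reactants: 21 C2 ketone (from here labelled as the right half: C2 ≡ C33, C10 ≡ C24, C17 ≡ C18)
Product: 26 right-half tertiary acetate (C33 methyl equatorial; C33–OAc axial; C24–OTBS; C18–OTBS), via lithium tertiary alkoxide 25 (not isolated)
Conditions: MeLi, Et2O/THF, –78 °C; then Ac2O, –78 °C → rt
Reagents that add atoms: methyllithium, [Li]C; acetic anhydride, CC(=O)OC(C)=O
Why: 1,2-Addition of methyllithium: the axial trajectory is blocked by the syn-axial C20 methyl, so methyl should enter equatorially and leave the C33 oxygen axial (cis to C21 and to the C18 arm) as in the target; acetylating the lithium alkoxide in the same flask avoids a separate esterification of a hindered tertiary alcohol.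

Step 19
Reactants: 26 right-half tertiary acetate
Product: 27 right-half diol (C18–OH; C24–OH; C33–OAc)
Conditions: 48% aq. HF, MeCN, rt
Reagents that add atoms: none
Why: Acidic fluoride desilylation should remove both silyl ethers and leave the tertiary acetate.

Step 20
Reactants: 27 right-half diol
Product: 28 right-half iodo alcohol (C18–I; C24–OH)
Conditions: I2, PPh3, imidazole, CH2Cl2, 0 °C
Reagents that add atoms: iodine, II
Why: Appel-type iodination should be selective for the primary hydroxyl over the neopentyl-type secondary one.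

Step 21
Reactants: 28 right-half iodo alcohol
Product: 29 right-half iodo ketone (C24=O; C18–I; C33–OAc)
Conditions: Dess–Martin periodinane, NaHCO3, CH2Cl2, rt
Reagents that add atoms: none
Why: Dess–Martin oxidation regenerates the C24 ketone and tolerates the primary iodide and the tertiary acetate.

Step 22
Reactants: 29 right-half iodo ketone; 24 left-half C17 iodide
Product: 31 coupled C10 silyl ether, via alkylzinc iodide 30 (not isolated)
Conditions: 29, Zn (activated), LiCl, THF, 40 °C; then 24, Ni(cod)2 (10 mol%), s-Bu-Pybox (20 mol%), DMA, rt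
Reagents that add atoms: none
Why: Alkyl–alkyl Negishi coupling: the organozinc tolerates ketone and ester, and nickel/pybox catalysis activates the β-branched primary iodide by halogen abstraction, so SN2-type hindrance is avoided; no stereocentre is touched.

Step 23
Reactants: 31 coupled C10 silyl ether
Product: 32 target CNP0148623.1
Conditions: HF·pyridine, THF, 0 °C → rt
Reagents that add atoms: none
Why: Fluoride desilylation frees the C10 hydroxyl; alkene, ketone and tertiary acetate should be inert.

**Compound list**

1 | pent-4-yn-1-ol | C#CCCCO | starting material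
2 | ethyl (triphenylphosphoranylidene)acetate | CCOC(=O)C=P(c1ccccc1)(c1ccccc1)c1ccccc1 | starting material
3 | pent-4-ynal (not isolated) | C#CCCC=O | intermediate
4 | ethyl (2E)-hept-2-en-6-ynoate | CCOC(=O)/C=C/CCC#C | intermediate
5 | (2E)-hept-2-en-6-yn-1-ol | OC/C=C/CCC#C | intermediate
6 | [(2S,3S)-3-(but-3-yn-1-yl)oxiran-2-yl]methanol | OC[C@@H]1O[C@H]1CCC#C | intermediate
7 | isopropenylmagnesium bromide | CC(=C)[Mg]Br | starting material
8 | (2R,3S)-2-(prop-1-en-2-yl)hept-6-yne-1,3-diol | OC[C@@H](C(C)=C)[C@@H](O)CCC#C | intermediate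
9 | (3R,4S)-3-{[tert-butyl(dimethyl)silyl]oxymethyl}-2-methyloct-1-en-7-yn-4-ol | CC(C)(C)[Si](C)(C)OC[C@@H](C(C)=C)[C@@H](O)CCC#C | intermediate
10 | (3R,4S)-3-{[tert-butyl(dimethyl)silyl]oxymethyl}-2-methyloct-1-en-7-yn-4-yl pivalate | CC(C)(C)[Si](C)(C)OC[C@@H](C(C)=C)[C@@H](OC(=O)C(C)(C)C)CCC#C | intermediate
11 | 2-acetoxy-2-methylpropanoyl chloride | CC(=O)OC(C)(C)C(Cl)=O | starting material
12 | (8S,9R)-2-acetoxy-9-{[tert-butyl(dimethyl)silyl]oxymethyl}-2,10-dimethyl-3-oxoundec-10-en-4-yn-8-yl pivalate | CC(C)(C)[Si](C)(C)OC[C@@H](C(C)=C)[C@@H](OC(=O)C(C)(C)C)CCC#CC(=O)C(C)(C)OC(C)=O | intermediate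
13 | (8S,9R)-9-{[tert-butyl(dimethyl)silyl]oxymethyl}-2-hydroxy-2,10-dimethyl-3-oxoundec-10-en-4-yn-8-yl pivalate (not isolated) | CC(C)(C)[Si](C)(C)OC[C@@H](C(C)=C)[C@@H](OC(=O)C(C)(C)C)CCC#CC(=O)C(C)(C)O | intermediate
14 | 5-[(3S,4R)-4-{[tert-butyl(dimethyl)silyl]oxymethyl}-5-methyl-3-(pivaloyloxy)hex-5-en-1-yl]-2,2-dimethylfuran-3(2H)-one | CC(C)(C)[Si](C)(C)OC[C@@H](C(C)=C)[C@@H](OC(=O)C(C)(C)C)CCC1=CC(=O)C(C)(C)O1 | intermediate
15 | tricyclic photoadduct: furanone/cyclobutane/cyclohexane, C5–O6 cis to C14–CH3, C17 arm cis to C14–CH3, C2–OPiv trans to the C17 arm | CC1(C)O[C@@]23CC[C@H](OC(=O)C(C)(C)C)[C@@H](CO[Si](C)(C)C(C)(C)C)[C@]2(C)C[C@H]3C1=O | intermediate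
16 | C10 trimethylsilyl enol ether (C10=C12) of 17 (not isolated) | CC(C)(C)[Si](C)(C)OC[C@@H]1[C@@H](OC(=O)C(C)(C)C)CC[C@@H]3OC(C)(C)C(O[Si](C)(C)C)=CC[C@@]13C | intermediate
17 | trans-fused 2,2-dimethyloxepan-3-one with C2–OPiv and C17–OTBS | CC(C)(C)[Si](C)(C)OC[C@@H]1[C@@H](OC(=O)C(C)(C)C)CC[C@@H]3OC(C)(C)C(=O)CC[C@@]13C | intermediate
18 | (10S)-alcohol of 17 | CC(C)(C)[Si](C)(C)OC[C@@H]1[C@@H](OC(=O)C(C)(C)C)CC[C@@H]3OC(C)(C)[C@@H](O)CC[C@@]13C | intermediate
19 | C10 TBS ether of 18 | CC(C)(C)[Si](C)(C)OC[C@@H]1[C@@H](OC(=O)C(C)(C)C)CC[C@@H]3OC(C)(C)[C@@H](O[Si](C)(C)C(C)(C)C)CC[C@@]13C | intermediate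
20 | C2 alcohol (C10–OTBS, C17–OTBS) | CC(C)(C)[Si](C)(C)OC[C@@H]1[C@@H](O)CC[C@@H]3OC(C)(C)[C@@H](O[Si](C)(C)C(C)(C)C)CC[C@@]13C | intermediate
21 | C2 ketone (C10–OTBS, C17–OTBS), common to both halves | CC(C)(C)[Si](C)(C)OC[C@@H]1C(=O)CC[C@@H]3OC(C)(C)[C@@H](O[Si](C)(C)C(C)(C)C)CC[C@@]13C | intermediate
22 | left half, C2 exocyclic methylene, C10–OTBS, C17–OTBS | C=C1CC[C@@H]2OC(C)(C)[C@@H](O[Si](C)(C)C(C)(C)C)CC[C@@]2(C)[C@@H]1CO[Si](C)(C)C(C)(C)C | intermediate
23 | left half, C17 alcohol | C=C1CC[C@@H]2OC(C)(C)[C@@H](O[Si](C)(C)C(C)(C)C)CC[C@@]2(C)[C@@H]1CO | intermediate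
24 | left half, C17 iodide | C=C1CC[C@@H]2OC(C)(C)[C@@H](O[Si](C)(C)C(C)(C)C)CC[C@@]2(C)[C@@H]1CI | intermediate
25 | right half, lithium C33 alkoxide (not isolated) | CC(C)(C)[Si](C)(C)OC[C@H]1[C@]2(C)CC[C@H](O[Si](C)(C)C(C)(C)C)C(C)(C)O[C@H]2CC[C@@]1(C)O[Li] | intermediate
26 | right half, C33 tertiary acetate, C24–OTBS, C18–OTBS | CC(C)(C)[Si](C)(C)OC[C@H]1[C@]2(C)CC[C@H](O[Si](C)(C)C(C)(C)C)C(C)(C)O[C@H]2CC[C@@]1(C)OC(C)=O | intermediate
27 | right half, C18/C24 diol | OC[C@H]1[C@]2(C)CC[C@H](O)C(C)(C)O[C@H]2CC[C@@]1(C)OC(C)=O | intermediate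
28 | right half, C18 iodide, C24 alcohol | IC[C@H]1[C@]2(C)CC[C@H](O)C(C)(C)O[C@H]2CC[C@@]1(C)OC(C)=O | intermediate
29 | right half, C18 iodide, C24 ketone | IC[C@H]1[C@]2(C)CCC(=O)C(C)(C)O[C@H]2CC[C@@]1(C)OC(C)=O | intermediate
30 | right half, C18 alkylzinc iodide (not isolated) | I[Zn]C[C@H]1[C@]2(C)CCC(=O)C(C)(C)O[C@H]2CC[C@@]1(C)OC(C)=O | intermediate
31 | C10 TBS ether of the target | C=C1CC[C@@H]2OC(C)(C)[C@@H](O[Si](C)(C)C(C)(C)C)CC[C@@]2(C)[C@@H]1CC[C@H]1[C@]2(C)CCC(=O)C(C)(C)O[C@H]2CC[C@@]1(C)OC(C)=O | intermediate
32 | CNP0148623.1 | C=C1CC[C@@H]2OC(C)(C)[C@@H](O)CC[C@@]2(C)[C@@H]1CC[C@H]1[C@]2(C)CCC(=O)C(C)(C)O[C@H]2CC[C@@]1(C)OC(C)=O | target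

**Step count**

Total: 23 steps. Longest linear sequence: 20 steps (1–14, 18–21, 22, 23); the left branch (15–17) joins at step 22.

**Steps most likely to fail**

Step 10 (proposed new method). The C5–C12 bond is a bond of the five-membered ring and lies close to the carbonyl plane, so it may overlap poorly with the activated carbonyl and fail to ionise. Ionic hydrogenation of the C10 ketone or loss of the primary silyl ether could then outrun fragmentation, and hydride delivery to C5 could be unselective. The fallback uses single-electron instead of Lewis acid activation and sets out from 15. Treatment with SmI2 (2.5 equiv) in THF/HMPA with MeOH at –78 → 0 °C should reduce the C10 ketone to its ketyl. Ketyl-induced opening of an α-keto cyclobutane is a known reaction type, and the bond expected to break here is C5–C12, because it gives the tertiary α-alkoxy radical at C5. That radical is reduced and protonated on the face away from the C14 methyl, which leaves the samarium(III) enolate F1. Aqueous work-up hydrolyses it, and the route is rejoined at 17.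

Step 22. Both coupling carbons are β-branched primary centres next to quaternary carbons. Transmetalation to nickel and the C–C bond-forming step may be slow, so that protodezincation of 30, β-hydride elimination from the alkylnickel or homocoupling take over. The fallback reverses the polarity and postpones the C24 oxidation; it sets out from 24 and 28. Iodide 24, which has no carbonyl group, is converted with activated magnesium in THF into the left-half alkylmagnesium iodide F2. Iodo alcohol 28 is deprotonated with MeMgCl (1.0 equiv, THF, –78 °C) to the chloromagnesium alkoxide F3. A copper-catalysed Kumada-type alkyl–alkyl coupling (Li2CuCl4 cat., THF/NMP, –30 → 0 °C), expected to be faster than attack on the hindered tertiary acetate, should give the coupled C24 alcohol F4. Dess–Martin oxidation of F4 rejoins the route at 31.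

Step 9. Ring closure through a four-atom tether is slower than through a three-atom one, so decay of the triplet, intramolecular hydrogen abstraction or secondary photolysis of the ketone product may compete. Rotation about C16–C14 and within the open chain may also lower the facial selectivity. The fallback replaces acyclic conformational control by a ring and sets out from 8. The diol is tied up with t-Bu2Si(OTf)2/2,6-lutidine as the (4S,5R)-dioxasilinane F5, in which the C3–C4 arm and the isopropenyl group are locked equatorial and gauche. Acyl Sonogashira coupling with 11 as in step 7 gives the ynone acetate F6. K2CO3/MeOH as in step 8 gives, through the hydroxy ynone F7, the silylene-bridged furanone F8. Irradiation as in step 9 should then give the silylene-bridged photoadduct F9, in which the trans-fused dioxasilinane allows only the chair leading to the configuration of 15. HF·pyridine removes the silylene to give the photoadduct diol F10. TBSCl/imidazole at the primary hydroxyl gives the mono-silyl ether F11, and PivCl/pyridine/DMAP rejoins the route at 15.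

**Further compounds**

F1 | step 10 | samarium(III) enolate (C10=C12) of 17 | CC(C)(C)[Si](C)(C)OC[C@@H]1[C@@H](OC(=O)C(C)(C)C)CC[C@@H]3OC(C)(C)C(O[Sm](I)I)=CC[C@@]13C
F2 | step 22 | left-half C17 alkylmagnesium iodide | C=C1CC[C@@H]2OC(C)(C)[C@@H](O[Si](C)(C)C(C)(C)C)CC[C@@]2(C)[C@@H]1C[Mg]I
F3 | step 22 | chloromagnesium C24 alkoxide of 28 | IC[C@H]1[C@]2(C)CC[C@H](O[Mg]Cl)C(C)(C)O[C@H]2CC[C@@]1(C)OC(C)=O
F4 | step 22 | coupled product with C24–OH and C10–OTBS | C=C1CC[C@@H]2OC(C)(C)[C@@H](O[Si](C)(C)C(C)(C)C)CC[C@@]2(C)[C@@H]1CC[C@H]1[C@]2(C)CC[C@H](O)C(C)(C)O[C@H]2CC[C@@]1(C)OC(C)=O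
F5 | step 9 | (4S,5R)-4-(but-3-yn-1-yl)-2,2-di-tert-butyl-5-(prop-1-en-2-yl)-1,3,2-dioxasilinane | CC(C)(C)[Si]1(C(C)(C)C)OC[C@@H](C(C)=C)[C@H](CCC#C)O1
F6 | step 9 | silylene-bridged ynone acetate | CC(C)(C)[Si]1(C(C)(C)C)OC[C@@H](C(C)=C)[C@H](CCC#CC(=O)C(C)(C)OC(C)=O)O1
F7 | step 9 | silylene-bridged hydroxy ynone (not isolated) | CC(C)(C)[Si]1(C(C)(C)C)OC[C@@H](C(C)=C)[C@H](CCC#CC(=O)C(C)(C)O)O1
F8 | step 9 | silylene-bridged furanone | CC(C)(C)[Si]1(C(C)(C)C)OC[C@@H](C(C)=C)[C@H](CCC2=CC(=O)C(C)(C)O2)O1
F9 | step 9 | silylene-bridged photoadduct | CC1(C)O[C@@]23CC[C@@H]4O[Si](C(C)(C)C)(C(C)(C)C)OC[C@H]4[C@]2(C)C[C@H]3C1=O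
F10 | step 9 | photoadduct C2/C17 diol | CC1(C)O[C@@]23CC[C@H](O)[C@@H](CO)[C@]2(C)C[C@H]3C1=O
F11 | step 9 | photoadduct with C17–OTBS and C2–OH | CC1(C)O[C@@]23CC[C@H](O)[C@@H](CO[Si](C)(C)C(C)(C)C)[C@]2(C)C[C@H]3C1=O
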